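**Strategy.** Ring C is cut at O1–C2 and C3–C4. The C8a oxygen and the C4a-bound C4 of ring A form an ortho-quinone methide, and C2–C3 is the vinyl group of a ring B styrene whose para (C4') methoxy group stabilises charge at C2. One acid-catalysed inverse-demand [4+2] cycloaddition therefore joins both halves, closes ring C, sets C2 (S) and delivers C4 already at the alcohol oxidation level as a methyl ether. The precursors are a ring A salicylaldehyde (free C8a hydroxyl, O5 silylated, C6 prenyl, C7 methoxy) and a 2-geranyl-3-silyloxy-4-methoxystyrene. Hydrolysis, oxidation and desilylation finish the flavanone.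

Key step: step 11

Remarks on the chemistry (assumptions):
- The enantiomer of the IDPi acid in step 11 is the one that gives 2S.
- Compound 21 is carried forward as a mixture of C4 epimers, because C4 becomes the carbonyl carbon in step 13.
- Ring B carries a triisopropylsilyl ether: an ortho-lithiated aryl TIPS ether resists anionic oxygen-to-carbon silyl migration in step 10 and tolerates the strong acid of step 11. Ring A keeps the smaller TBS group next to the reacting carbon.
- The C8a hydroxyl is masked as a 4-methoxybenzyl ether, removed oxidatively without touching the aryl TBS ether.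
- Prenyl = 3-methylbut-2-en-1-yl; geranyl = (2E)-3,7-dimethylocta-2,6-dien-1-yl.

**Ring A aldehyde**

Step 1
Reactants: 1 2,4,6-trihydroxybenzaldehyde
Product: 2 2,6-dihydroxy-4-methoxybenzaldehyde
Conditions: Me2SO4 (1.0 equiv), K2CO3 (1.0 equiv), acetone, 0 °C → rt
Reagents that add atoms: dimethyl sulfate, COS(=O)(=O)OC
Why: Williamson O-methylation should select the 4-hydroxyl, which is para to the formyl group, the most acidic, and the only one not held in a hydrogen bond to the carbonyl.

Step 2
Reactants: 3 2-methylbut-3-en-2-ol
Product: 5 methyl 2-methylbut-3-en-2-yl carbonate, via lithium 2-methylbut-3-en-2-olate 4 (not isolated)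
Conditions: n-BuLi, THF, −78 °C; then ClCO2Me, −78 °C → rt
Reagents that add atoms: methyl chloroformate, COC(=O)Cl
Why: O-acylation of the preformed lithium alkoxide is the standard way to a tertiary allylic carbonate and avoids acid, so the allyl system is not transposed.

Step 3
Reactants: 2 2,6-dihydroxy-4-methoxybenzaldehyde; 5 methyl 2-methylbut-3-en-2-yl carbonate
Product: 6 2-hydroxy-4-methoxy-6-(2-methylbut-3-en-2-yloxy)benzaldehyde
Conditions: Pd(PPh3)4 (3 mol%), THF, 0 °C → rt
Reagents that add atoms: none
Why: In this Tsuji–Trost O-allylation zerovalent palladium ionises the carbonate to a 1,1-dimethyl-π-allyl complex, the phenoxide attacks its more substituted end under kinetic control, and the second phenol stays chelated to the formyl group so the reaction should stop at the mono-ether.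

Step 4
Reactants: 6 2-hydroxy-4-methoxy-6-(2-methylbut-3-en-2-yloxy)benzaldehyde
Product: 7 4-methoxy-2-(4-methoxybenzyloxy)-6-(2-methylbut-3-en-2-yloxy)benzaldehyde
Conditions: PMBCl (1.1 equiv), K2CO3, n-Bu4NI (cat.), DMF, rt → 40 °C
Reagents that add atoms: 4-methoxybenzyl chloride, COc1ccc(CCl)cc1
Why: Williamson benzylation of the chelated phenol proceeds in K2CO3/DMF at a temperature well below the onset of rearrangement of the tertiary allyl ether.

Step 5
Reactants: 7 4-methoxy-2-(4-methoxybenzyloxy)-6-(2-methylbut-3-en-2-yloxy)benzaldehyde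
Product: 8 2-hydroxy-4-methoxy-6-(4-methoxybenzyloxy)-3-prenylbenzaldehyde
Conditions: Eu(fod)3 [europium tris(6,6,7,7,8,8,8-heptafluoro-2,2-dimethyloctane-3,5-dionate)] (10 mol%), CHCl3, 50 °C
Reagents that add atoms: none
Why: In this aromatic Claisen rearrangement the terminal CH2 of the tertiary ether bonds to the only free ortho carbon, which turns the reversed ether into a normal prenyl group beside the methoxy group, and enolisation restores the phenol.

Step 6
Reactants: 8 2-hydroxy-4-methoxy-6-(4-methoxybenzyloxy)-3-prenylbenzaldehyde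
Product: 9 2-(tert-butyldimethylsilyloxy)-4-methoxy-6-(4-methoxybenzyloxy)-3-prenylbenzaldehyde
Conditions: TBSOTf (1.3 equiv), 2,6-lutidine, CH2Cl2, 0 °C
Reagents that add atoms: tert-butyldimethylsilyl triflate, CC(C)(C)[Si](C)(C)OS(=O)(=O)C(F)(F)F
Why: The silyl triflate with a hindered pyridine base is reactive enough to silylate a chelated phenol flanked by two ortho groups, and the benzyl ether, aldehyde and alkene are inert to it at 0 °C.

Step 7
Reactants: 9 2-(tert-butyldimethylsilyloxy)-4-methoxy-6-(4-methoxybenzyloxy)-3-prenylbenzaldehyde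
Product: 10 2-(tert-butyldimethylsilyloxy)-6-hydroxy-4-methoxy-3-prenylbenzaldehyde
Conditions: DDQ (1.3 equiv), CH2Cl2/pH 7 phosphate buffer (10:1), 0 °C → rt
Reagents that add atoms: none
Why: Oxidative 4-methoxybenzyl ether cleavage (hydride abstraction from the benzylic CH2, then hydrolysis) is neutral, so the aryl silyl ether, the aldehyde and the prenyl group, which has no free phenol beside it, should survive.

**Ring B styrene**

Step 8
Reactants: 11 2-bromoisovanillin (2-bromo-3-hydroxy-4-methoxybenzaldehyde)
Product: 12 2-bromo-4-methoxy-3-(triisopropylsilyloxy)benzaldehyde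
Conditions: TIPSOTf (1.2 equiv), 2,6-lutidine, CH2Cl2, 0 °C → rt
Reagents that add atoms: triisopropylsilyl triflate, CC(C)[Si](C(C)C)(C(C)C)OS(=O)(=O)C(F)(F)F
Why: Silyl triflate silylation of the phenol flanked by bromine and methoxy gives an ether bulky enough to resist silyl migration to an adjacent carbanion and acid-promoted loss later.

Step 9
Reactants: 12 2-bromo-4-methoxy-3-(triisopropylsilyloxy)benzaldehyde
Product: 13 2-bromo-1-ethenyl-4-methoxy-3-(triisopropylsilyloxy)benzene
Conditions: Ph3PCH3Br, n-BuLi, THF, 0 °C; then 12, −78 °C → rt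
Reagents that add atoms: methyltriphenylphosphonium bromide, C[P+](c1ccccc1)(c1ccccc1)c1ccccc1.[Br-]
Why: Wittig methylenation of a non-enolisable aryl aldehyde with the preformed ylide leaves the aryl bromide and silyl ether untouched, and placing it before the metalation removes the need to protect the aldehyde.

Step 10
Reactants: 13 2-bromo-1-ethenyl-4-methoxy-3-(triisopropylsilyloxy)benzene; 14 geranyl bromide
Product: 17 1-ethenyl-2-geranyl-4-methoxy-3-(triisopropylsilyloxy)benzene, via aryllithium 15 (not isolated), via arylcopper 16 (not isolated)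
Conditions: t-BuLi (2.05 equiv), THF, −78 °C; CuBr·SMe2 (1.0 equiv), −78 → −40 °C; then 14, −40 → 0 °C
Reagents that add atoms: none
Why: Bromine–lithium exchange outruns addition to the styrene at −78 °C, and the arylcopper formed by transmetalation alkylates geranyl bromide at its primary carbon in an SN2-type allylic substitution, keeping the E alkene because attack at the other allyl terminus would build a quaternary centre between two ortho substituents.

**Key step**

Step 11
Reactants: 10 2-(tert-butyldimethylsilyloxy)-6-hydroxy-4-methoxy-3-prenylbenzaldehyde; 17 1-ethenyl-2-geranyl-4-methoxy-3-(triisopropylsilyloxy)benzene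
Product: 20 (2S,4S)-5-(tert-butyldimethylsilyloxy)-2-[2-geranyl-4-methoxy-3-(triisopropylsilyloxy)phenyl]-4,7-dimethoxy-6-prenylchroman, via dimethyl acetal 18 (not isolated), via ortho-quinone methide 19 (not isolated)
Conditions: IDPi acid [BINOL-derived imidodiphosphorimidate, 3,3'-bis(3,5-bis(trifluoromethyl)phenyl), N-triflyl] (5 mol%, enantiomer chosen for the 2S configuration of 20), HC(OMe)3 (1.5 equiv), 17 (1.2 equiv), 4 Å MS, CH2Cl2, −60 → −30 °C
Reagents that add atoms: trimethyl orthoformate, COC(OC)OC
Why: Proposed new method: acid-catalysed acetalisation of 10 and loss of methanol from 18 give the 4-methoxy ortho-quinone methide 19, present in protonated form as a benzylic oxocarbenium ion paired with the confined chiral IDPi anion; the styrene CH2 of 17 (future C3) attacks C4 while charge grows at C2, stabilised by the para C4' methoxy group, until the C8a oxygen bonds to C2. The closest known reaction types are the racemic Lewis acid union of salicylaldehydes, orthoformates and styrenes to 2,4-cis-4-alkoxyflavans and chiral phosphoric acid catalysed [4+2] reactions of ortho-quinone methides with styrenes, and their merger under a chiral counter-anion is the new element. Ring C closes by an asynchronous inverse-demand hetero-[4+2] cycloaddition across O1=C8a–C4a=C4, which in the stepwise limit is a six-membered closure of the phenol oxygen onto the C2 benzylic cation. C2 (S) is set by the chiral anion, which shields one face of the ion pair so that the styrene is taken up and closed from one side only; C4 follows from the endo-type approach that places the aryl group cis to the methoxy group, and it is erased in step 13. Regiochemistry follows from the polarity of the styrene, only the C8a oxygen can close because O5 is silylated, and both silyl ethers keep the phenols from adding to the prenyl and geranyl alkenes under acid. The selectivity the step needs is O1–C2 closure faster than five-membered capture of the C2 cation by the neighbouring geranyl alkene, which the contact ion pair, the low temperature and the phenol oxygen held next to the developing cation should secure.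

**Endgame**

Step 12
Reactants: 20 (2S,4S)-5-(tert-butyldimethylsilyloxy)-2-[2-geranyl-4-methoxy-3-(triisopropylsilyloxy)phenyl]-4,7-dimethoxy-6-prenylchroman
Product: 21 (2S,4RS)-5-(tert-butyldimethylsilyloxy)-2-[2-geranyl-4-methoxy-3-(triisopropylsilyloxy)phenyl]-7-methoxy-6-prenylchroman-4-ol
Conditions: PPTS (0.2 equiv), THF/H2O (4:1), 35 °C
Reagents that add atoms: water, O
Why: SN1 solvolysis is easy because the C4 cation is stabilised by the three ring A oxygens ortho and para to C4a, water in large excess captures it, C2 is not involved, and aryl silyl ethers and trisubstituted alkenes tolerate this weak acid.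

Step 13
Reactants: 21 (2S,4RS)-5-(tert-butyldimethylsilyloxy)-2-[2-geranyl-4-methoxy-3-(triisopropylsilyloxy)phenyl]-7-methoxy-6-prenylchroman-4-ol
Product: 22 (2S)-5-(tert-butyldimethylsilyloxy)-2-[2-geranyl-4-methoxy-3-(triisopropylsilyloxy)phenyl]-7-methoxy-6-prenylchroman-4-one
Conditions: Dess–Martin periodinane (1.5 equiv), pyridine (5 equiv), CH2Cl2, 0 °C → rt
Reagents that add atoms: none
Why: Dess–Martin oxidation converts both C4 epimers of the benzylic alcohol to the ketone under buffered, non-basic conditions that cannot open the pyranone by retro-oxa-Michael reaction, so C2 stays S.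

Step 14
Reactants: 22 (2S)-5-(tert-butyldimethylsilyloxy)-2-[2-geranyl-4-methoxy-3-(triisopropylsilyloxy)phenyl]-7-methoxy-6-prenylchroman-4-one
Product: 23 (2S)-2-(2-geranyl-3-hydroxy-4-methoxyphenyl)-5-hydroxy-7-methoxy-6-prenylchroman-4-one (CNP0241771.1)
Conditions: TBAF (3 equiv), AcOH (3 equiv), THF, 0 °C → rt
Reagents that add atoms: none
Why: Fluoride cleaves both aryl silyl ethers, and the acetic acid buffer keeps the medium from becoming basic, which prevents E1cB opening to the chalcone and hence racemisation at C2.

**Compound list**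

1 | 2,4,6-trihydroxybenzaldehyde | O=Cc1c(O)cc(O)cc1O | starting material
2 | 2,6-dihydroxy-4-methoxybenzaldehyde | COc1cc(O)c(C=O)c(O)c1 | intermediate
3 | 2-methylbut-3-en-2-ol | CC(C)(O)C=C | starting material
4 | lithium 2-methylbut-3-en-2-olate (not isolated) | [Li+].CC(C)([O-])C=C | intermediate
5 | methyl 2-methylbut-3-en-2-yl carbonate | COC(=O)OC(C)(C)C=C | intermediate
6 | 2-hydroxy-4-methoxy-6-(2-methylbut-3-en-2-yloxy)benzaldehyde | COc1cc(O)c(C=O)c(OC(C)(C)C=C)c1 | intermediate
7 | 4-methoxy-2-(4-methoxybenzyloxy)-6-(2-methylbut-3-en-2-yloxy)benzaldehyde | COc1ccc(COc2cc(OC)cc(OC(C)(C)C=C)c2C=O)cc1 | intermediate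
8 | 2-hydroxy-4-methoxy-6-(4-methoxybenzyloxy)-3-prenylbenzaldehyde | COc1ccc(COc2cc(OC)c(CC=C(C)C)c(O)c2C=O)cc1 | intermediate
9 | 2-(tert-butyldimethylsilyloxy)-4-methoxy-6-(4-methoxybenzyloxy)-3-prenylbenzaldehyde | COc1ccc(COc2cc(OC)c(CC=C(C)C)c(O[Si](C)(C)C(C)(C)C)c2C=O)cc1 | intermediate
10 | 2-(tert-butyldimethylsilyloxy)-6-hydroxy-4-methoxy-3-prenylbenzaldehyde (ring A partner) | COc1cc(O)c(C=O)c(O[Si](C)(C)C(C)(C)C)c1CC=C(C)C | intermediate
11 | 2-bromoisovanillin | COc1ccc(C=O)c(Br)c1O | starting material
12 | 2-bromo-4-methoxy-3-(triisopropylsilyloxy)benzaldehyde | COc1ccc(C=O)c(Br)c1O[Si](C(C)C)(C(C)C)C(C)C | intermediate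
13 | 2-bromo-1-ethenyl-4-methoxy-3-(triisopropylsilyloxy)benzene | COc1ccc(C=C)c(Br)c1O[Si](C(C)C)(C(C)C)C(C)C | intermediate
14 | geranyl bromide | CC(C)=CCC/C(C)=C/CBr | starting material
15 | [6-ethenyl-3-methoxy-2-(triisopropylsilyloxy)phenyl]lithium (not isolated) | COc1ccc(C=C)c([Li])c1O[Si](C(C)C)(C(C)C)C(C)C | intermediate
16 | [6-ethenyl-3-methoxy-2-(triisopropylsilyloxy)phenyl]copper (not isolated) | COc1ccc(C=C)c([Cu])c1O[Si](C(C)C)(C(C)C)C(C)C | intermediate
17 | 1-ethenyl-2-geranyl-4-methoxy-3-(triisopropylsilyloxy)benzene (ring B partner) | COc1ccc(C=C)c(C/C=C(\C)CCC=C(C)C)c1O[Si](C(C)C)(C(C)C)C(C)C | intermediate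
18 | dimethyl acetal of 10 (not isolated) | COC(OC)c1c(O)cc(OC)c(CC=C(C)C)c1O[Si](C)(C)C(C)(C)C | intermediate
19 | (E)-4-methoxy ortho-quinone methide from 18 (not isolated) | CO/C=C1/C(=O)C=C(OC)C(CC=C(C)C)=C1O[Si](C)(C)C(C)(C)C | intermediate
20 | (2S,4S)-5-(tert-butyldimethylsilyloxy)-2-[2-geranyl-4-methoxy-3-(triisopropylsilyloxy)phenyl]-4,7-dimethoxy-6-prenylchroman | COc1ccc([C@@H]2C[C@H](OC)c3c(cc(OC)c(CC=C(C)C)c3O[Si](C)(C)C(C)(C)C)O2)c(C/C=C(\C)CCC=C(C)C)c1O[Si](C(C)C)(C(C)C)C(C)C | intermediate
21 | (2S,4RS)-5-(tert-butyldimethylsilyloxy)-2-[2-geranyl-4-methoxy-3-(triisopropylsilyloxy)phenyl]-7-methoxy-6-prenylchroman-4-ol (C4 epimers) | COc1ccc([C@@H]2CC(O)c3c(cc(OC)c(CC=C(C)C)c3O[Si](C)(C)C(C)(C)C)O2)c(C/C=C(\C)CCC=C(C)C)c1O[Si](C(C)C)(C(C)C)C(C)C | intermediate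
22 | (2S)-5-(tert-butyldimethylsilyloxy)-2-[2-geranyl-4-methoxy-3-(triisopropylsilyloxy)phenyl]-7-methoxy-6-prenylchroman-4-one | COc1ccc([C@@H]2CC(=O)c3c(cc(OC)c(CC=C(C)C)c3O[Si](C)(C)C(C)(C)C)O2)c(C/C=C(\C)CCC=C(C)C)c1O[Si](C(C)C)(C(C)C)C(C)C | intermediate
23 | (2S)-2-(2-geranyl-3-hydroxy-4-methoxyphenyl)-5-hydroxy-7-methoxy-6-prenylchroman-4-one | COc1ccc([C@@H]2CC(=O)c3c(cc(OC)c(CC=C(C)C)c3O)O2)c(C/C=C(\C)CCC=C(C)C)c1O | target

**Step count.** Total: 14 steps. Longest linear sequence: 10 steps (1, 3, 4, 5, 6, 7, 11, 12, 13, 14).

**Steps most likely to fail**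

Step 11. Two processes can defeat it: weak facial control at C2 by the chiral anion, and interception of the C2 cation by the geranyl alkene or acid-promoted consumption of the styrene before ring closure. The fallback secures C2 by resolution instead of catalyst control and uses only the known Lewis acid reaction type. Setting out from 10 and 17, Sc(OTf)3 (10 mol%) with HC(OMe)3 in CH2Cl2 at low temperature should give the racemic 2,4-cis 4-methoxyflavan, that is 20 together with its mirror image, (2R,4R)-5-(tert-butyldimethylsilyloxy)-2-[2-geranyl-4-methoxy-3-(triisopropylsilyloxy)phenyl]-4,7-dimethoxy-6-prenylchroman F1. Preparative chromatography on a chiral stationary phase separates the two, and the route is rejoined at 20.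

Step 12. The C4 cation may lose a C3 proton to give the flav-3-ene, or alkylate the electron-rich C8 of a second molecule, instead of taking up water. The fallback replaces solvolysis by oxidation. Setting out from 20, DDQ in wet CH2Cl2 at 0 °C abstracts the C4 hydride, which is activated by ring A and the methoxy group; water adds to the methoxy-oxocarbenium ion and methanol is lost, giving the ketone directly. The route is rejoined at 22 and one step is saved; no compound outside the list is made (F0).

Step 3. The kinetically formed tertiary aryl ether may re-ionise on palladium and drift to the linear prenyl ether, or the π-allyl complex may alkylate the ring carbon. The fallback builds the tertiary ether without a π-allyl intermediate. Setting out from 2, CuCl2·2H2O (cat.), DBU and 3-chloro-3-methylbut-1-yne in MeCN at 0 °C should give 2-hydroxy-4-methoxy-6-(2-methylbut-3-yn-2-yloxy)benzaldehyde F2. Semi-hydrogenation of the alkyne (H2, Pd/CaCO3 poisoned with Pb(OAc)2, quinoline, EtOAc) then rejoins the route at 6.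

**Further compounds**

F1 | step 11 | (2R,4R)-5-(tert-butyldimethylsilyloxy)-2-[2-geranyl-4-methoxy-3-(triisopropylsilyloxy)phenyl]-4,7-dimethoxy-6-prenylchroman | COc1ccc([C@H]2C[C@@H](OC)c3c(cc(OC)c(CC=C(C)C)c3O[Si](C)(C)C(C)(C)C)O2)c(C/C=C(\C)CCC=C(C)C)c1O[Si](C(C)C)(C(C)C)C(C)C
F0 | step 12 | none | none
F2 | step 3 | 2-hydroxy-4-methoxy-6-(2-methylbut-3-yn-2-yloxy)benzaldehyde | COc1cc(O)c(C=O)c(OC(C)(C)C#C)c1
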